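(The numbers in the tables were generated by integration on assumed constants; scatter was added.)

**No constants.** We hold no rate constants, so we read the flask against the two earlier runs.

all flasks: impurity 0.47 mM

|  | substrate | reagent | free catalyst | remark |
|---|---|---|---|---|
| larch | 2 M | 1.6 M | 1.2 mM | run made earlier |
| cedar | 2 M | 1.6 M | 1.8 mM | run made earlier |
| flask | 2.0 M | 1.60 M | 2.4 mM |  |

| larch: time / d | larch: product / % | cedar: time / d | cedar: product / % |
|---|---|---|---|
| 0.500 | 4.8 | 0.500 | 8.1 |
| 0.833 | 5.0 | 1.67 | 23.3 |
| 1.67 | 12.4 | 3.00 | 38.0 |
| 3.00 | 23.0 | 4.00 | 45.7 |
| 6.00 | 40.2 | 6.00 | 57.8 |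

(each reading ± 1 percentage point)

- apparent order in reagent when 20 % of the substrate are converted (percent change of the rate of making product for one percent more reagent charged)

- the analysis behind the earlier runs scatters by 1 percentage point, standard deviation
- reactions considered so far: substrate + free catalyst <-> catalyst intermediate A; reagent + catalyst intermediate A -> catalyst intermediate B; catalyst intermediate C -> free catalyst + product; catalyst intermediate B <-> by-product + catalyst intermediate C; free catalyst + impurity -> spent catalyst
- no earlier run changes the charge of reagent; that part of a forecast is a guess

**Working catalyst.** Each impurity takes one free catalyst away for good, and we take that loss off the charge before we compare the runs. We reckon with the working catalyst, the charged [free catalyst] less the charged [impurity]: 0.730 mM in larch, 1.33 mM in cedar, 1.93 mM in the flask. Suppose time counts in proportion to it. Then the 6.00 d of larch equal 3.29 d of cedar, where cedar's readings give 40.3 %. Larch read 40.2 %.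

**The curve.** On this clock the flask runs 1.45 times as fast as cedar. Cedar's first reading, 8.1 %, falls at 0.345 d in the flask. Cedar's slope across 20 % conversion, scaled up, gives our flask rate there, 0.377 M d⁻¹, a reading with its scatter. Cedar's last point, 57.8 %, falls at 4.13 d. Beyond it the curve flattens towards 80.0 % product: one reagent goes per product, and the reagent charge is smaller than the substrate charge, which makes it the limiting reagent.

**Reagent order.** Both earlier runs hold 1.6 M of reagent, so they do not vary it; our guess, and it is no more, lies below one. The forecast says 0.85, on the ground that “the order is near one”.

**The result.** The flask gives an order of 0.67, and product reaches 80.0 % by 100 d.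

    substrate + free catalyst ⇌ catalyst intermediate A (K = 1.39 M⁻¹, k = 17.6 M⁻¹ h⁻¹)
    reagent + catalyst intermediate A → catalyst intermediate B (k = 19.6 M⁻¹ h⁻¹)
    catalyst intermediate C → free catalyst + product (k = 42.5 h⁻¹)
    catalyst intermediate B ⇌ by-product + catalyst intermediate C (K = 4.43 M, k = 2540 h⁻¹)
    free catalyst + impurity → spent catalyst (k = 25300 M⁻¹ h⁻¹)

**The correction.** The flask makes product at 0.376 M d⁻¹ at 20 % conversion, close to our 0.377 M d⁻¹. Spent catalyst stands at 19.6 % of the charge, the 19.6 % we subtracted. A second run of this flask takes away the loss of free catalyst to impurity, which is one part of what sets its rate. That run goes 1.24 times as fast at 20 % conversion, and the charge over working catalyst is 1.24. In this flask the same loss also lifts the apparent order in free catalyst at 20 % conversion: without it that order is 1.0, with it 1.2.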